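Ring B (C5, C6, C7, C8, C9, C10) is closed last, at the C9–C10 bond, by a proton-initiated cation–olefin cyclisation. The step exploits the isoprenoid spacing of the methyl-bearing carbons C10 and C8 of ring B. Protonation of the C1=C10 alkene of ring A gives the C10 cation, the E C8=C9 alkene captures it, and loss of H-7 leaves the C7=C8 alkene, the latent cis-7,8-diol. One operation sets C10, C9 and the trans ring fusion. The precursor is a monocyclic cyclohexene, made by an enantioselective Diels–Alder reaction of methacrolein with a triene derived from β-farnesene, whose terminal 1,3-diene is masked as a sulfolene.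

Key step: step 7

Remark: labdane numbering is used for all compounds, including the acyclic and monocyclic ones.
Assumption: the (S)-oxazaborolidinium salt is taken to shield the face of bound methacrolein that leads to the (1S,2R) adduct. If the sense of induction is the opposite one, the equally available (R)-catalyst is used.

Step 1
Reactants: 1 (E)-β-farnesene
Product: 2 farnesene sulfolene, 3-[(3E)-4,8-dimethylnona-3,7-dien-1-yl]-2,5-dihydrothiophene 1,1-dioxide
Conditions: SO2 (condensed, excess), 2,6-di-tert-butyl-4-methylphenol (cat.), CH2Cl2, sealed tube, 40 °C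
Reagents that add atoms: sulfur dioxide, O=S=O
Why: Cheletropic addition of SO2 takes place only at the conjugated s-cis diene and masks C13–C16 against the cycloaddition, the acid and the OsO4 of later steps.

Step 2
Reactants: 2 farnesene sulfolene
Product: 4 enal, (2E,6E)-9-(1,1-dioxo-2,5-dihydrothiophen-3-yl)-2,6-dimethylnona-2,6-dienal, via allylic alcohol 3 (not isolated)
Conditions: SeO2 (0.3 equiv), t-BuOOH, CH2Cl2, 0 °C to rt; then MnO2 (excess) added to the filtered CH2Cl2 solution, rt
Reagents that add atoms: tert-butyl hydroperoxide, CC(C)(C)OO; selenium dioxide (oxygen relay), O=[Se]=O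
Why: SeO2 allylic oxidation (ene reaction, then [2,3]-sigmatropic shift) attacks the most electron-rich terminal trisubstituted alkene at its E methyl group (the future C1), and MnO2 oxidises the allylic alcohol to the E enal.

Step 3
Reactants: 4 enal
Product: 5 triene, 3-[(3E,7E)-4,8-dimethyldeca-3,7,9-trien-1-yl]-2,5-dihydrothiophene 1,1-dioxide
Conditions: Ph3PCH3Br, KN(SiMe3)2, THF, 0 °C; ylide solution (1.0 equiv) added slowly to 4, −78 to 0 °C
Reagents that add atoms: methyltriphenylphosphonium bromide, C[P+](c1ccccc1)(c1ccccc1)c1ccccc1.[Br-]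
Why: Wittig methylenation of the aldehyde should be faster than deprotonation of the sulfolene when no excess ylide is present, and it gives the E-configured 1-alkyl-2-methylbuta-1,3-diene (C2=C1–C10=C5).

Step 4
Reactants: 5 triene; 6 methacrolein
Product: 8 ring A alcohol, {(1S,2R)-2-[(3E)-6-(1,1-dioxo-2,5-dihydrothiophen-3-yl)-3-methylhex-3-en-1-yl]-1,3-dimethylcyclohex-3-en-1-yl}methanol, via ring A aldehyde 7 (not isolated)
Conditions: (S)-3,3-diphenyl-1-(2-methylphenyl)tetrahydro-1H,3H-pyrrolo[1,2-c][1,3,2]oxazaborole (20 mol %) + HN(SO2CF3)2 (18 mol %), CH2Cl2, −78 to −40 °C; then MeOH, NaBH4, −40 to 0 °C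
Reagents that add atoms: methacrolein (6), C=C(C)C=O
Why: In this Lewis-acid-catalysed enantioselective Diels–Alder reaction the unsubstituted terminus C2 bonds first to the β-carbon of the bound enal (ortho regiochemistry), endo orientation of the formyl group sets C19 cis to the C5 chain, the catalyst sets the absolute configuration at C4 and C5, and NaBH4 reduces the aldehyde in the same flask.

Step 5
Reactants: 9 methyl 2-[bis(2,2,2-trifluoroethoxy)phosphoryl]acetate
Product: 10 2-[bis(2,2,2-trifluoroethoxy)phosphoryl]acetic acid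
Conditions: LiOH (1.0 equiv), THF–H2O, 0 °C; then 1 M HCl
Reagents that add atoms: lithium hydroxide, [Li+].[OH-]
Why: Saponification with one equivalent of hydroxide at low temperature should cleave the carboxylic methyl ester before the phosphonate esters are attacked.

Step 6
Reactants: 8 ring A alcohol; 10 phosphonoacetic acid
Product: 11 monocyclic phosphonoacetate, the 2-[bis(2,2,2-trifluoroethoxy)phosphoryl]acetate ester of 8
Conditions: N,N'-dicyclohexylcarbodiimide, 4-(dimethylamino)pyridine (cat.), CH2Cl2, 0 °C to rt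
Reagents that add atoms: 2-[bis(2,2,2-trifluoroethoxy)phosphoryl]acetic acid (10), OC(=O)CP(=O)(OCC(F)(F)F)OCC(F)(F)F
Why: Steglich esterification is done at the monocyclic stage because the neopentyl C19 alcohol is not yet flanked by an axial C20 methyl group, and the acyl group serves both as acid-stable protection and as the olefination handle.

Step 7
Reactants: 11 monocyclic phosphonoacetate
Product: 14 labd-7-ene bicycle (trans-decalin with 5α-H, 9α-H, 10β-CH3, 4α-CH3, C7=C8 alkene, 9β-[2-(1,1-dioxo-2,5-dihydrothiophen-3-yl)ethyl] chain and 4β-CH2O-phosphonoacetate), via C10 cation 12 (not isolated), via C8 cation 13 (not isolated)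
Conditions: FSO3H (8 equiv), 2-nitropropane, −78 °C, 30 min; then Et3N, −78 °C
Reagents that add atoms: none
Why: FSO3H protonates the ring A alkene at C1 to give the tertiary C10 cation 12, C9 of the E C8=C9 alkene attacks it to give the tertiary C8 cation 13, and the Et3N quench removes H-7 and leaves the C7=C8 alkene. The closest known reaction type is the superacid (or Lewis-acid-assisted Brønsted acid) cyclisation of monocyclic α-cyclogeranyl-type terpenoids and of farnesyl esters to drim-7-enes. Ring B closes in a cationic 6-endo-trig mode through a chair-like transition state in which the C5–C6 bond is equatorial on ring A. C10 is controlled by the resident C5 stereocentre, since the chair–chair arrangement brings C9 to the α lobe of the cation, which makes the new bond equatorial and the C20 methyl group axial (trans-decalin). C9 is controlled by the E geometry of the alkene through anti addition, which places C11 equatorial (9α-H). The step needs chemoselectivity among three alkenes and regioselective proton loss, and these rest on four features: the sulfolene alkene is deactivated by its two allylic C–SO2 bonds, ester and phosphonate are only reversibly protonated and carry no acid-labile alkyl group, protonation of C8=C9 is reversible and unproductive, and the endocyclic trisubstituted alkene is the usual outcome of such quenches.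

Step 8
Reactants: 14 labd-7-ene bicycle
Product: 15 7α,8α-diol of 14
Conditions: OsO4 (5 mol %), N-methylmorpholine N-oxide (1.05 equiv), acetone–H2O, rt
Reagents that add atoms: N-methylmorpholine N-oxide, C[N+]1([O-])CCOCC1; water, O; osmium tetroxide (oxygen relay), O=[Os](=O)(=O)=O
Why: Catalytic syn dihydroxylation should take place on the α face of C7=C8, opposite the axial C20 methyl group and the β-oriented C9 chain, which sets 7α-OH and 8α-OH together, while the electron-poor sulfolene alkene reacts more slowly.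

Step 9
Reactants: 15 diol sulfolene
Product: 16 7α,8α-dihydroxylabda-13(16),14-dien-19-yl 2-[bis(2,2,2-trifluoroethoxy)phosphoryl]acetate
Conditions: toluene, 2,6-di-tert-butyl-4-methylphenol (cat.), 120 °C, slow N2 sweep
Reagents that add atoms: none
Why: Retro-cheletropic extrusion of SO2 from the 3-substituted sulfolene releases the 2-substituted buta-1,3-diene regiospecifically and touches no stereocentre.

Step 10
Reactants: 16 diene diol phosphonoacetate; 17 4-[(tert-butyldimethylsilyl)oxy]benzaldehyde
Product: 18 7α,8α-dihydroxylabda-13(16),14-dien-19-yl (Z)-3-{4-[(tert-butyldimethylsilyl)oxy]phenyl}prop-2-enoate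
Conditions: KN(SiMe3)2 (1.05 equiv), 18-crown-6, THF, −78 °C; then 17, −78 °C
Reagents that add atoms: 4-[(tert-butyldimethylsilyl)oxy]benzaldehyde (17), O=Cc1ccc(O[Si](C)(C)C(C)(C)C)cc1
Why: In the Still–Gennari variant of the Horner–Wadsworth–Emmons reaction the trifluoroethyl phosphonate makes elimination of the kinetic adduct fast and so gives the Z enoate, and the phosphonate CH2 is far more acidic than the two hydroxyl groups, so one equivalent of base suffices.

Step 11
Reactants: 18 silyl ether
Product: 19 target, 7α,8α-dihydroxylabda-13(16),14-dien-19-yl (Z)-4-hydroxycinnamate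
Conditions: Bu4NF–AcOH (1:1), THF, 0 °C, exclusion of light
Reagents that add atoms: none
Why: Fluoride-mediated desilylation of the aryl silyl ether under buffered conditions avoids a free phenoxide and light, the two agents that would isomerise the Z alkene.

Compound list
1 | (E)-β-farnesene, (6E)-7,11-dimethyl-3-methylidenedodeca-1,6,10-triene | CC(C)=CCC/C(C)=C/CCC(=C)C=C | starting material
2 | 3-[(3E)-4,8-dimethylnona-3,7-dien-1-yl]-2,5-dihydrothiophene 1,1-dioxide | CC(C)=CCC/C(C)=C/CCC1=CCS(=O)(=O)C1 | intermediate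
3 | 3-[(3E,7E)-9-hydroxy-4,8-dimethylnona-3,7-dien-1-yl]-2,5-dihydrothiophene 1,1-dioxide | OC/C(C)=C/CC/C(C)=C/CCC1=CCS(=O)(=O)C1 | intermediate
4 | (2E,6E)-9-(1,1-dioxo-2,5-dihydrothiophen-3-yl)-2,6-dimethylnona-2,6-dienal | O=C/C(C)=C/CC/C(C)=C/CCC1=CCS(=O)(=O)C1 | intermediate
5 | 3-[(3E,7E)-4,8-dimethyldeca-3,7,9-trien-1-yl]-2,5-dihydrothiophene 1,1-dioxide | C=C/C(C)=C/CC/C(C)=C/CCC1=CCS(=O)(=O)C1 | intermediate
6 | methacrolein | C=C(C)C=O | starting material
7 | (1S,2R)-2-[(3E)-6-(1,1-dioxo-2,5-dihydrothiophen-3-yl)-3-methylhex-3-en-1-yl]-1,3-dimethylcyclohex-3-ene-1-carbaldehyde | O=S1(=O)CC=C(CC/C=C(\C)CC[C@H]2[C@@](C)(C=O)CCC=C2C)C1 | intermediate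
8 | {(1S,2R)-2-[(3E)-6-(1,1-dioxo-2,5-dihydrothiophen-3-yl)-3-methylhex-3-en-1-yl]-1,3-dimethylcyclohex-3-en-1-yl}methanol | O=S1(=O)CC=C(CC/C=C(\C)CC[C@H]2[C@@](C)(CO)CCC=C2C)C1 | intermediate
9 | methyl 2-[bis(2,2,2-trifluoroethoxy)phosphoryl]acetate | COC(=O)CP(=O)(OCC(F)(F)F)OCC(F)(F)F | starting material
10 | 2-[bis(2,2,2-trifluoroethoxy)phosphoryl]acetic acid | OC(=O)CP(=O)(OCC(F)(F)F)OCC(F)(F)F | intermediate
11 | 2-[bis(2,2,2-trifluoroethoxy)phosphoryl]acetate ester of 8 | O=S1(=O)CC=C(CC/C=C(\C)CC[C@H]2[C@@](C)(COC(=O)CP(=O)(OCC(F)(F)F)OCC(F)(F)F)CCC=C2C)C1 | intermediate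
12 | monocyclic tertiary C10 cation, fluorosulfate ion pair | O=S1(=O)CC=C(CC/C=C(\C)CC[C@H]2[C@@](C)(COC(=O)CP(=O)(OCC(F)(F)F)OCC(F)(F)F)CCC[C+]2C)C1.[O-]S(=O)(=O)F | intermediate
13 | bicyclic tertiary C8 cation, fluorosulfate ion pair | O=S1(=O)CC=C(CC[C@H]2[C+](C)CC[C@H]3[C@@](C)(COC(=O)CP(=O)(OCC(F)(F)F)OCC(F)(F)F)CCC[C@@]32C)C1.[O-]S(=O)(=O)F | intermediate
14 | labd-7-ene bicycle with C13–C16 sulfolene and 19-O-phosphonoacetate (5α-H, 9α-H, 10β-CH3) | O=S1(=O)CC=C(CC[C@H]2C(C)=CC[C@H]3[C@@](C)(COC(=O)CP(=O)(OCC(F)(F)F)OCC(F)(F)F)CCC[C@@]32C)C1 | intermediate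
15 | 7α,8α-diol of 14 | O=S1(=O)CC=C(CC[C@H]2[C@](C)(O)[C@H](O)C[C@H]3[C@@](C)(COC(=O)CP(=O)(OCC(F)(F)F)OCC(F)(F)F)CCC[C@@]32C)C1 | intermediate
16 | 7α,8α-dihydroxylabda-13(16),14-dien-19-yl 2-[bis(2,2,2-trifluoroethoxy)phosphoryl]acetate | C=CC(=C)CC[C@H]1[C@](C)(O)[C@H](O)C[C@H]2[C@@](C)(COC(=O)CP(=O)(OCC(F)(F)F)OCC(F)(F)F)CCC[C@@]21C | intermediate
17 | 4-[(tert-butyldimethylsilyl)oxy]benzaldehyde | O=Cc1ccc(O[Si](C)(C)C(C)(C)C)cc1 | starting material
18 | 7α,8α-dihydroxylabda-13(16),14-dien-19-yl (Z)-3-{4-[(tert-butyldimethylsilyl)oxy]phenyl}prop-2-enoate | C=CC(=C)CC[C@H]1[C@](C)(O)[C@H](O)C[C@H]2[C@@](C)(COC(=O)/C=C\c3ccc(O[Si](C)(C)C(C)(C)C)cc3)CCC[C@@]21C | intermediate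
19 | 7α,8α-dihydroxylabda-13(16),14-dien-19-yl (Z)-4-hydroxycinnamate (CNP0254560.1) | C=CC(=C)CC[C@H]1[C@](C)(O)[C@H](O)C[C@H]2[C@@](C)(COC(=O)/C=C\c3ccc(O)cc3)CCC[C@@]21C | target

Total step count: 11. Longest linear sequence: 10 steps (steps 1–4 and 6–11, from 1).

Steps most likely to fail

Step 7.
- What may go wrong: the C8 cation may lose a proton in three directions. The C10 cation may lose H-5 or undergo a 1,2-hydride shift, so that the C5 configuration erodes. Closure through the other lobe of the cation would give the cis-decalin, and a protonated C8=C9 alkene may close onto C1 instead.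
- Fallback (sets out from 8, comes back at 14): the cation is made by ionisation instead of protonation. Iodoetherification of 8 (I2, NaHCO3, MeCN, 0 °C) should give the bridged iodo ether F1, with a C19–O–C10 bridge on the β face and a 1α-iodide. Bu3SnH removes the iodide and gives the 6-oxabicyclo[3.2.1]octane ether F2. SnCl4 in CH2Cl2 at −78 °C ionises only the tertiary C10–O bond. The departing alkoxide shields the β face, C9 attacks from the α face, and the bicyclic C19 alcohol F3 should result without free superacid. Esterification of F3 with 10 (N,N'-dicyclohexylcarbodiimide) returns to 14.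

Step 4.
- What may go wrong: the formyl group may approach exo instead of endo, so that C19 and the C5 chain come out trans. The methyl group on C10 of the diene may erode the ortho regioselectivity. Facial shielding of the α-substituted enal may be incomplete.
- Fallback (sets out from 5, comes back at 8): an exo preference is turned to advantage by exchanging the roles of the two C4 substituents. Commercial 2-methylidenepropane-1,3-diol is monosilylated (t-BuMe2SiCl, imidazole) to the allylic alcohol F4 and oxidised with MnO2 to the 2-(silyloxymethyl)acrolein F5. Exo cycloaddition of F5 to 5 under the same kind of catalysis places CH2OSi cis and CHO trans to the C5 chain in the aldehyde F6. The formyl group is taken down to the C18 methyl group through the tosylhydrazone F7 (TsNHNH2), which is reduced with catecholborane and then NaOAc to the silyl ether F8. Bu4NF then gives 8.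

Step 8.
- What may go wrong: the sulfolene alkene may be osmylated in competition, because the C7=C8 alkene is trisubstituted and hindered.
- Fallback (sets out from 14, comes back at 16): the diene mask is changed before the oxidation. Thermolysis of 14 (toluene, 120 °C) gives the triene F9. Fe2(CO)9 binds only the conjugated diene and gives the tricarbonyliron complex F10. Stoichiometric OsO4 in pyridine (no amine oxide, reductive work-up with NaHSO3) dihydroxylates the only free alkene from the α face to the complexed diol F11. Me3NO removes the metal and gives 16.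

Further compounds
F1 | step 7 | bridged iodo ether of 8 (10β,19-epoxide, 1α-iodide) | O=S1(=O)CC=C(CC/C=C(\C)CC[C@H]2[C@]3(C)CC[C@H](I)[C@@]2(C)OC3)C1
F2 | step 7 | 6-oxabicyclo[3.2.1]octane ether (10β,19-epoxide) | O=S1(=O)CC=C(CC/C=C(\C)CC[C@H]2[C@]3(C)CCC[C@@]2(C)OC3)C1
F3 | step 7 | labd-7-en-19-ol bicycle with C13–C16 sulfolene | O=S1(=O)CC=C(CC[C@H]2C(C)=CC[C@H]3[C@@](C)(CO)CCC[C@@]32C)C1
F4 | step 4 | 2-({[tert-butyl(dimethyl)silyl]oxy}methyl)prop-2-en-1-ol | C=C(CO)CO[Si](C)(C)C(C)(C)C
F5 | step 4 | 2-({[tert-butyl(dimethyl)silyl]oxy}methyl)prop-2-enal | C=C(C=O)CO[Si](C)(C)C(C)(C)C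
F6 | step 4 | exo adduct, ring A aldehyde with CHO trans and CH2OSi cis to the C5 chain | O=S1(=O)CC=C(CC/C=C(\C)CC[C@H]2[C@@](C=O)(CO[Si](C)(C)C(C)(C)C)CCC=C2C)C1
F7 | step 4 | tosylhydrazone of F6 | O=S1(=O)CC=C(CC/C=C(\C)CC[C@H]2[C@@](/C=N/NS(=O)(=O)c3ccc(C)cc3)(CO[Si](C)(C)C(C)(C)C)CCC=C2C)C1
F8 | step 4 | tert-butyldimethylsilyl ether of 8 | O=S1(=O)CC=C(CC/C=C(\C)CC[C@H]2[C@@](C)(CO[Si](C)(C)C(C)(C)C)CCC=C2C)C1
F9 | step 8 | labda-7,13(16),14-trien-19-yl 2-[bis(2,2,2-trifluoroethoxy)phosphoryl]acetate | C=CC(=C)CC[C@H]1C(C)=CC[C@H]2[C@@](C)(COC(=O)CP(=O)(OCC(F)(F)F)OCC(F)(F)F)CCC[C@@]21C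
F10 | step 8 | tricarbonyliron complex of the 13(16),14-diene of F9 | C=CC(=C)CC[C@H]1C(C)=CC[C@H]2[C@@](C)(COC(=O)CP(=O)(OCC(F)(F)F)OCC(F)(F)F)CCC[C@@]21C.[Fe].[C-]#[O+].[C-]#[O+].[C-]#[O+]
F11 | step 8 | tricarbonyliron complex of 16 | C=CC(=C)CC[C@H]1[C@](C)(O)[C@H](O)C[C@H]2[C@@](C)(COC(=O)CP(=O)(OCC(F)(F)F)OCC(F)(F)F)CCC[C@@]21C.[Fe].[C-]#[O+].[C-]#[O+].[C-]#[O+]
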